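All runs come from a simulation for an exercise; scatter was added.

In a one-step world, substrate simply turns into product in proportion to what is left. The last reading of the midnight run, 27.3 % at 5.00 min, then gives a rate constant of 0.0638 min⁻¹ and 79.7 % of the charge at 25 min, still climbing towards the whole charge.

- midnight: substrate 0.10 M; reagent in the second phase 0.080 M; the very flask that is asked about, followed so far
- flask: substrate 0.10 M; reagent in the second phase 0.0800 M; time 25 min; volume of the second phase over the first 0.25

- midnight (time / min: product / %): 0.417: 0.2; 1.33: 3.7; 2.50: 13.0; 4.00: 20.8; 5.00: 27.3

(standard deviation of a reading: 1 percentage point)

- in the second phase: reagent in the second phase; everything else is in the first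
- charges count per volume of the first phase; a concentration in a rate is the amount of a species over the volume of its own phase; every rate counts per litre of the first phase
- what was read earlier has a scatter of 1 percentage point, one standard deviation
- the earlier runs hold the two phases in the same ratio of volumes as the flask asked about

- the product standing at 25 min, as a percentage of the substrate charged
- the change that raises the amount of product at 25 min, in percent of the substrate charged most ("none" if none brings more than 2 percentage points) (Friday's / Monday's / none)
- amount of product at 25 min, in percent of the substrate charged, after Friday's

- Friday's: doubling the amount of reagent in the second phase, all else as stated
- Monday's: doubling the transfer coefficient of the reagent in the second phase, all else as stated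

Now add the crossing of the reagent from the second phase. The midnight run's first reading is 0.2 %, where the one-step curve gives 2.62 %. From 1.33 min to 5.00 min the run climbs at a read slope of 0.0643 min⁻¹ as a fraction of the charge, which puts the start of that line at about 0.755 min. That delay is small beside the time asked about, so it barely moves the number.

Now add the charges. If one reagent makes one product, which is our assumption, the reagent is the limiting reagent. The ceiling, reagent charged over substrate charged, is then 80.0 % of the substrate.

We join the two ends with an exponential: the measured slope at the start, the ceiling at the end, and a time constant of ceiling over slope, 12.4 min. Starting from the last reading, our own reckoning gives 69.4 %. Monday's keeps the ceiling, so it can gain at most 11 percentage points on that reckoning. Friday's raises reagent over substrate to 160 %, so on the same assumption the substrate becomes the limit, and if the slope doubles, which we also assume, our reckoning gives 96.0 %.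

The forecast gives 71 % at 25 min (range 60 % to 77 %), names Friday's as the better change, and gives 98 % after it (range 86 % to 100 %), with “the reagent capping yield at 80%”. Our 69.4 % lies below its figure but inside its range, and our 96.0 % for Friday's lies below its 98 % but also inside its range.

The flask gives 72.4 % at 25 min. Friday's gives 98.8 %, a gain of 26 points against 2 points for Monday's, so the choice is Friday's.

    reagent in the reaction phase ⇌ reagent in the second phase, rate k1*([reagent in the reaction phase] - [reagent in the second phase]/K1) per volume of the first phase (partition coefficient = 0.420, kL = 4.10 × 10⁻⁴ s⁻¹)
    substrate + reagent in the reaction phase → product (k = 0.0550 M⁻¹ s⁻¹)

Left standing until 250 min, the flask holds 80.0 %, level with the ceiling of 80.0 %. One more flask, charged with 0.25 M of substrate, has a ceiling of 32.0 %, and at 25 min it holds 31.8 % of product with 68 % of its substrate left.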